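**Strategy**

- Cuts, in retrosynthetic order: the three O–benzyl bonds; O1–C2 of ring C (hemiacetal back to phenol plus aldehyde); C2 back to a vinyl group on C3; and C3–Cα, an aldol bond between a ring A allenyl ketone and 4-(benzyloxy)benzaldehyde.
- Enabling feature: C3 is flanked by the C4 ketone, the aldehyde-level C2 and the carbinol Cα, and ring C is only the O1–C2 hemiacetal of this β-ketoaldehyde aldol. C2 can therefore travel as a vinyl group on C3, and ring C closes on its own once that vinyl is cleaved.
- Forward: ring A is bought with the C6 methoxy group, benzylated, degraded to the phenol, C-methylated (C8), formylated (C4) and turned into the allenyl ketone. A boron reductive aldol then joins the chain and ring B, freeing O1 and cleaving the vinyl group close ring C, and hydrogenolysis finishes.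
- Stereochemistry: C3 and Cα arise together in the aldol (Z-dienolborinate, chair transition state, syn; the Ipc ligands on boron select the aldehyde face). C2 settles by hemiacetal equilibration.

Key step: step 11

Conventions: locants O1 to C8a follow chroman-4-one numbering of the target and Cα is the exocyclic carbinol carbon. Ring A is the benzo ring, ring B the 4-oxyphenyl ring and ring C the pyranone ring. ArSi = 4,6-bis(benzyloxy)-2-[(tert-butyldimethylsilyl)oxy]-5-methoxy-3-methylphenyl; ArOH = 4,6-bis(benzyloxy)-2-hydroxy-5-methoxy-3-methylphenyl; Ipc = isopinocampheyl.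

Remark 1: C2 is a hemiacetal carbon that can equilibrate through the open hydroxy-aldehyde; the (2S) anomer drawn, with the C2 hydroxyl trans to the C3 side chain, is assumed to be the form adopted at equilibrium.

Remark 2: the borane antipode in step 11 is assigned by analogy with the Si-face preference of (Z)-enol diisopinocampheylborinates whose Ipc groups come from (+)-α-pinene; the sense is to be confirmed on the first run (Mosher ester of 19), and the borane from (−)-α-pinene would be used instead if it proves opposite.

**Route**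

Step 1
Reactants: 1 methyl 3,5-dihydroxy-4-methoxybenzoate
Product: 2 methyl 3,5-bis(benzyloxy)-4-methoxybenzoate
Conditions: BnBr, K2CO3, DMF, 60 °C
Reagents that add atoms: benzyl bromide, BrCc1ccccc1
Why: Williamson etherification of the two equivalent phenols with carbonate as base, conditions under which the methyl ester and the aryl methyl ether are inert.

Step 2
Reactants: 2 methyl 3,5-bis(benzyloxy)-4-methoxybenzoate
Product: 3 [3,5-bis(benzyloxy)-4-methoxyphenyl]methanol
Conditions: LiAlH4, THF, 0 °C to rt; Fieser work-up (H2O, aq NaOH)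
Reagents that add atoms: none
Why: Hydride reduction of the aryl ester to the benzylic alcohol, which leaves aryl benzyl and methyl ethers untouched.

Step 3
Reactants: 3 [3,5-bis(benzyloxy)-4-methoxyphenyl]methanol
Product: 4 3,5-bis(benzyloxy)-4-methoxybenzaldehyde
Conditions: activated MnO2, CH2Cl2, rt
Reagents that add atoms: none
Why: Chemoselective MnO2 oxidation of an electron-rich benzylic alcohol, which stops at the aldehyde.

Step 4
Reactants: 4 3,5-bis(benzyloxy)-4-methoxybenzaldehyde
Product: 6 3,5-bis(benzyloxy)-4-methoxyphenol, via aryl formate 5 (not isolated)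
Conditions: mCPBA, CH2Cl2, 0 °C to rt; aq Na2S2O3/NaHCO3 wash; then K2CO3 (cat.), MeOH, rt
Reagents that add atoms: 3-chloroperoxybenzoic acid (mCPBA), OOC(=O)c1cccc(Cl)c1
Why: Baeyer–Villiger oxidation in its Dakin-like mode, in which the electron-rich 3,4,5-trioxygenated aryl group migrates to oxygen to give formate 5, followed by mild transesterification that frees the phenol (excess peracid is removed before the oxidisable phenol is released).

Step 5
Reactants: 6 3,5-bis(benzyloxy)-4-methoxyphenol
Product: 7 4,6-bis(benzyloxy)-2-hydroxy-5-methoxybenzaldehyde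
Conditions: MgCl2, Et3N, (CH2O)n, MeCN, reflux; dilute aq HCl work-up
Reagents that add atoms: paraformaldehyde (reacting as formaldehyde), C=O
Why: Casnati–Skattebøl ortho-formylation, in which the magnesium phenoxide directs formaldehyde to a carbon next to the phenol oxygen (the two are equivalent) and a second formaldehyde oxidises the hydroxymethyl stage to the aldehyde, whose chelation discourages a second formylation.

Step 6
Reactants: 7 4,6-bis(benzyloxy)-2-hydroxy-5-methoxybenzaldehyde
Product: 10 3,5-bis(benzyloxy)-4-methoxy-2-methylphenol, via ethyl carbonate 8 (not isolated), via ortho-quinone methide 9 (not isolated)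
Conditions: ClCO2Et, Et3N, THF, 0 °C; filter; then NaBH4, THF/H2O, 0 °C to rt
Reagents that add atoms: none
Why: Carbonate-activated borohydride deoxygenation of a salicylaldehyde: reduction of the formyl group of 8 triggers carbonate transfer and elimination to ortho-quinone methide 9, which borohydride reduces to the methyl group, a sequence that spares the benzyl ethers.

Step 7
Reactants: 10 3,5-bis(benzyloxy)-4-methoxy-2-methylphenol
Product: 11 4,6-bis(benzyloxy)-2-hydroxy-5-methoxy-3-methylbenzaldehyde
Conditions: MgCl2, Et3N, (CH2O)n, MeCN, reflux; dilute aq HCl work-up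
Reagents that add atoms: paraformaldehyde (reacting as formaldehyde), C=O
Why: The same magnesium-mediated ortho-formylation, now without any regiochemical choice because the single free ring carbon lies next to the phenol oxygen.

Step 8
Reactants: 11 4,6-bis(benzyloxy)-2-hydroxy-5-methoxy-3-methylbenzaldehyde
Product: 12 4,6-bis(benzyloxy)-2-[(tert-butyldimethylsilyl)oxy]-5-methoxy-3-methylbenzaldehyde
Conditions: TBSCl, imidazole, DMF, rt to 40 °C
Reagents that add atoms: tert-butyldimethylsilyl chloride (TBSCl), CC(C)(C)[Si](C)(C)Cl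
Why: Standard silyl ether formation on a phenol, which labels the future O1 as the one oxygen that can later be unmasked with fluoride while the benzyl ethers stay.

Step 9
Reactants: 12 4,6-bis(benzyloxy)-2-[(tert-butyldimethylsilyl)oxy]-5-methoxy-3-methylbenzaldehyde
Product: 13 1-(ArSi)but-3-yn-1-ol (racemic)
Conditions: propargyl bromide, Zn dust, THF/sat. aq NH4Cl, 0 °C to rt
Reagents that add atoms: propargyl bromide, C#CCBr
Why: Barbier propargylation, in which the allenylzinc reagent formed in the flask adds to the hindered aldehyde through a cyclic SE2' transition state and the aqueous medium protonates the alkoxide before the neighbouring aryl silyl group can migrate; the carbinol centre is removed in step 10, and any allenyl carbinol regioisomer is oxidised to the same ketone 15.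

Step 10
Reactants: 13 1-(ArSi)but-3-yn-1-ol
Product: 15 1-(ArSi)buta-2,3-dien-1-one, via propargyl ketone 14 (not isolated)
Conditions: Dess–Martin periodinane, NaHCO3, CH2Cl2, 0 °C to rt; then Et3N (cat.), CH2Cl2, 0 °C
Reagents that add atoms: none
Why: Dess–Martin oxidation gives propargyl ketone 14, whose doubly activated CH2 is isomerised by catalytic amine into conjugation as the allenyl ketone, a standard entry to 1,2-allenyl ketones, while the silyl group on O1 rules out oxa-Michael closure.

Step 11
Reactants: 15 1-(ArSi)buta-2,3-dien-1-one; 16 4-(benzyloxy)benzaldehyde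
Product: 19 (2S)-1-(ArSi)-2-[(S)-[4-(benzyloxy)phenyl](hydroxy)methyl]but-3-en-1-one, via (Z)-dienolborinate 17 (not isolated), via boron aldolate 18 (not isolated)
Conditions: (−)-(Ipc)2BH [Ipc from (+)-α-pinene], Et2O, −40 to 0 °C; then 16, −78 °C; then pH 7 buffer (Na2HPO4/NaH2PO4), MeOH, 30% H2O2, 0 °C
Reagents that add atoms: none
Why: Proposed new method: the s-cis allenyl ketone 15 should undergo concerted 1,4-hydroboration by (Ipc)2BH through a six-membered transition state (boron to the carbonyl oxygen, hydride to the central allene carbon), which can only deliver the (Z)-dienolborinate 17 with the vinyl group on the α-carbon; the closest known reaction type is the chiral dialkylborane reductive aldol of allenyl esters and acrylamides, extended here to an aryl allenyl ketone. Dienolborinate 17 should then add to aldehyde 16 at its α-carbon through a closed Zimmerman–Traxler chair with the aldehyde aryl group equatorial, forming the C3–Cα bond and, after oxidative release from boron aldolate 18, the complete carbon skeleton; no ring is closed in this step. The syn relationship of C3 and Cα follows from the Z enolate geometry in the chair, and the absolute configuration (2S and S at the carbinol in 19) from the Ipc ligands, which are expected to steer the enolate to the Si face of 16 since neither partner carries a stereocentre. The step needs 1,4-hydroboration rather than carbonyl reduction or alkene hydroboration, α- rather than γ-attack of the dienolate, syn selectivity and aldehyde face selectivity: the cyclic boron transition states secure the first three, the ketone has no second enolisable position, the twisted 2,6-disubstituted aroyl group favours the s-cis allenone and the Z enolate, aldehyde 16 cannot enolise, and the silyl group on O1 blocks oxa-Michael closure onto the allenone.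

Step 12
Reactants: 19 (2S)-1-(ArSi)-2-[(S)-[4-(benzyloxy)phenyl](hydroxy)methyl]but-3-en-1-one
Product: 20 (2S)-1-(ArOH)-2-[(S)-[4-(benzyloxy)phenyl](hydroxy)methyl]but-3-en-1-one
Conditions: Bu4NF, AcOH (1:1), THF, 0 °C
Reagents that add atoms: none
Why: Fluoride-mediated desilylation of an aryl silyl ether, buffered with acetic acid so that the phenoxide cannot start retro-aldol cleavage, C3 epimerisation or migration of the vinyl group into conjugation.

Step 13
Reactants: 20 (2S)-1-(ArOH)-2-[(S)-[4-(benzyloxy)phenyl](hydroxy)methyl]but-3-en-1-one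
Product: 23 (2S,3R)-5,7-bis(benzyloxy)-3-[(S)-[4-(benzyloxy)phenyl](hydroxy)methyl]-2-hydroxy-6-methoxy-8-methyl-2,3-dihydro-4H-chromen-4-one, via vicinal diol 21 (not isolated), via β-ketoaldehyde 22 (not isolated)
Conditions: OsO4 (cat.), NaIO4, 2,6-lutidine, dioxane/H2O, rt, short reaction time
Reagents that add atoms: osmium tetroxide OsO4, O=[Os](=O)(=O)=O; sodium periodate NaIO4, [Na+].[O-]I(=O)(=O)=O
Why: Lemieux–Johnson cleavage (catalytic OsO4 dihydroxylation of the only alkene to diol 21, then periodate scission to β-ketoaldehyde 22 under lutidine buffering) is followed by spontaneous 6-exo-trig addition of the free O1–H to the new aldehyde carbon, which closes ring C as the hemiacetal; C2 settles under thermodynamic control with its hydroxyl trans to the C3 side chain, while C3 and Cα are carried through unchanged.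

Step 14
Reactants: 23 (2S,3R)-5,7-bis(benzyloxy)-3-[(S)-[4-(benzyloxy)phenyl](hydroxy)methyl]-2-hydroxy-6-methoxy-8-methyl-2,3-dihydro-4H-chromen-4-one
Product: 24 (2S,3R)-2,5,7-trihydroxy-3-[(S)-hydroxy(4-hydroxyphenyl)methyl]-6-methoxy-8-methyl-2,3-dihydro-4H-chromen-4-one (CNP0141808.1)
Conditions: H2 (1 atm), 10% Pd/C, EtOAc, rt, stopped at full conversion
Reagents that add atoms: none
Why: Heterogeneous catalytic hydrogenolysis, in which aryl benzyl ethers are cleaved much faster than a free secondary benzylic alcohol in a neutral aprotic solvent, while the hydrogen-bonded 2-hydroxyaryl ketone and the hemiacetal are not reduced and no stereocentre is touched.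

**Compound list**

1 | methyl 3,5-dihydroxy-4-methoxybenzoate | COC(=O)c1cc(O)c(OC)c(O)c1 | starting material
2 | methyl 3,5-bis(benzyloxy)-4-methoxybenzoate | COC(=O)c1cc(OCc2ccccc2)c(OC)c(OCc2ccccc2)c1 | intermediate
3 | [3,5-bis(benzyloxy)-4-methoxyphenyl]methanol | OCc1cc(OCc2ccccc2)c(OC)c(OCc2ccccc2)c1 | intermediate
4 | 3,5-bis(benzyloxy)-4-methoxybenzaldehyde | O=Cc1cc(OCc2ccccc2)c(OC)c(OCc2ccccc2)c1 | intermediate
5 | 3,5-bis(benzyloxy)-4-methoxyphenyl formate; not isolated | O=COc1cc(OCc2ccccc2)c(OC)c(OCc2ccccc2)c1 | intermediate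
6 | 3,5-bis(benzyloxy)-4-methoxyphenol | COc1c(OCc2ccccc2)cc(O)cc1OCc1ccccc1 | intermediate
7 | 4,6-bis(benzyloxy)-2-hydroxy-5-methoxybenzaldehyde | COc1c(OCc2ccccc2)cc(O)c(C=O)c1OCc1ccccc1 | intermediate
8 | 3,5-bis(benzyloxy)-2-formyl-4-methoxyphenyl ethyl carbonate; not isolated | CCOC(=O)Oc1cc(OCc2ccccc2)c(OC)c(OCc2ccccc2)c1C=O | intermediate
9 | 3,5-bis(benzyloxy)-4-methoxy-6-methylidenecyclohexa-2,4-dien-1-one; not isolated | C=C1C(=O)C=C(OCc2ccccc2)C(OC)=C1OCc1ccccc1 | intermediate
10 | 3,5-bis(benzyloxy)-4-methoxy-2-methylphenol | COc1c(OCc2ccccc2)cc(O)c(C)c1OCc1ccccc1 | intermediate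
11 | 4,6-bis(benzyloxy)-2-hydroxy-5-methoxy-3-methylbenzaldehyde | COc1c(OCc2ccccc2)c(C)c(O)c(C=O)c1OCc1ccccc1 | intermediate
12 | 4,6-bis(benzyloxy)-2-[(tert-butyldimethylsilyl)oxy]-5-methoxy-3-methylbenzaldehyde | COc1c(OCc2ccccc2)c(C)c(O[Si](C)(C)C(C)(C)C)c(C=O)c1OCc1ccccc1 | intermediate
13 | 1-{4,6-bis(benzyloxy)-2-[(tert-butyldimethylsilyl)oxy]-5-methoxy-3-methylphenyl}but-3-yn-1-ol, racemic | COc1c(OCc2ccccc2)c(C)c(O[Si](C)(C)C(C)(C)C)c(C(O)CC#C)c1OCc1ccccc1 | intermediate
14 | 1-{4,6-bis(benzyloxy)-2-[(tert-butyldimethylsilyl)oxy]-5-methoxy-3-methylphenyl}but-3-yn-1-one; not isolated | COc1c(OCc2ccccc2)c(C)c(O[Si](C)(C)C(C)(C)C)c(C(=O)CC#C)c1OCc1ccccc1 | intermediate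
15 | 1-{4,6-bis(benzyloxy)-2-[(tert-butyldimethylsilyl)oxy]-5-methoxy-3-methylphenyl}buta-2,3-dien-1-one | COc1c(OCc2ccccc2)c(C)c(O[Si](C)(C)C(C)(C)C)c(C(=O)C=C=C)c1OCc1ccccc1 | intermediate
16 | 4-(benzyloxy)benzaldehyde | O=Cc1ccc(OCc2ccccc2)cc1 | starting material
17 | (1Z)-1-{4,6-bis(benzyloxy)-2-[(tert-butyldimethylsilyl)oxy]-5-methoxy-3-methylphenyl}buta-1,3-dien-1-yl diisopinocampheylborinate, Ipc groups from (+)-α-pinene; not isolated | C=C/C=C(\OB([C@@H]1C[C@@H]2C[C@@H](C2(C)C)[C@H]1C)[C@@H]1C[C@@H]2C[C@@H](C2(C)C)[C@H]1C)c1c(O[Si](C)(C)C(C)(C)C)c(C)c(OCc2ccccc2)c(OC)c1OCc1ccccc1 | intermediate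
18 | O-(diisopinocampheylboryl) derivative of 19 at the carbinol oxygen (boron aldolate); not isolated | COc1c(OCc2ccccc2)c(C)c(O[Si](C)(C)C(C)(C)C)c(c1OCc1ccccc1)C(=O)[C@H]([C@H](OB([C@@H]1C[C@@H]2C[C@@H](C2(C)C)[C@H]1C)[C@@H]1C[C@@H]2C[C@@H](C2(C)C)[C@H]1C)c1ccc(OCc2ccccc2)cc1)C=C | intermediate
19 | (2S)-1-{4,6-bis(benzyloxy)-2-[(tert-butyldimethylsilyl)oxy]-5-methoxy-3-methylphenyl}-2-[(S)-[4-(benzyloxy)phenyl](hydroxy)methyl]but-3-en-1-one | COc1c(OCc2ccccc2)c(C)c(O[Si](C)(C)C(C)(C)C)c(c1OCc1ccccc1)C(=O)[C@H]([C@H](O)c1ccc(OCc2ccccc2)cc1)C=C | intermediate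
20 | (2S)-1-[4,6-bis(benzyloxy)-2-hydroxy-5-methoxy-3-methylphenyl]-2-[(S)-[4-(benzyloxy)phenyl](hydroxy)methyl]but-3-en-1-one | COc1c(OCc2ccccc2)c(C)c(O)c(c1OCc1ccccc1)C(=O)[C@H]([C@H](O)c1ccc(OCc2ccccc2)cc1)C=C | intermediate
21 | (2R)-1-[4,6-bis(benzyloxy)-2-hydroxy-5-methoxy-3-methylphenyl]-2-[(S)-[4-(benzyloxy)phenyl](hydroxy)methyl]-3,4-dihydroxybutan-1-one, both epimers at the new carbinol carbon; not isolated | COc1c(OCc2ccccc2)c(C)c(O)c(c1OCc1ccccc1)C(=O)[C@H]([C@H](O)c1ccc(OCc2ccccc2)cc1)C(O)CO | intermediate
22 | (2R)-3-[4,6-bis(benzyloxy)-2-hydroxy-5-methoxy-3-methylphenyl]-2-[(S)-[4-(benzyloxy)phenyl](hydroxy)methyl]-3-oxopropanal; not isolated | COc1c(OCc2ccccc2)c(C)c(O)c(c1OCc1ccccc1)C(=O)[C@H]([C@H](O)c1ccc(OCc2ccccc2)cc1)C=O | intermediate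
23 | (2S,3R)-5,7-bis(benzyloxy)-3-[(S)-[4-(benzyloxy)phenyl](hydroxy)methyl]-2-hydroxy-6-methoxy-8-methyl-2,3-dihydro-4H-chromen-4-one | COc1c(OCc2ccccc2)c(C)c2c(c1OCc1ccccc1)C(=O)[C@H]([C@H](O)c1ccc(OCc3ccccc3)cc1)[C@@H](O)O2 | intermediate
24 | (2S,3R)-2,5,7-trihydroxy-3-[(S)-hydroxy(4-hydroxyphenyl)methyl]-6-methoxy-8-methyl-2,3-dihydro-4H-chromen-4-one | COc1c(O)c(C)c2c(c1O)C(=O)[C@H]([C@H](O)c1ccc(O)cc1)[C@@H](O)O2 | target

**Step count and risks**

Total step count: 14. Longest linear sequence: 14 steps, from 1 to 24; aldehyde 16 is bought and enters at step 11.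

Steps most likely to fail:

1. Step 11 (proposed new method). The borane may reduce the ketone or hydroborate the terminal allene double bond instead of adding 1,4. The hindered dienolborinate may add sluggishly to the electron-rich aldehyde. The facial selectivity may be low or opposite to the assignment. The fallback uses known chemistry and sets out from aldehyde 12. Barbier allylation (allyl bromide, Zn dust, THF/sat. aq NH4Cl) should give 1-{4,6-bis(benzyloxy)-2-[(tert-butyldimethylsilyl)oxy]-5-methoxy-3-methylphenyl}but-3-en-1-ol F1. Dess–Martin oxidation (NaHCO3, CH2Cl2) should then give 1-{4,6-bis(benzyloxy)-2-[(tert-butyldimethylsilyl)oxy]-5-methoxy-3-methylphenyl}but-3-en-1-one F2. Soft enolisation of F2 with (−)-(Ipc)2BOTf and iPr2NEt in CH2Cl2 at −78 °C, a standard chiral boron enolate aldol protocol, removes a proton from the doubly activated CH2 and should give the same (Z)-dienolborinate 17. Addition of 16 and the buffered peroxide work-up of step 11 bring the sequence back to the route at 19. This detour also bypasses the allenyl ketone 15, should that compound prove too unstable to handle.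

2. Step 13. Periodate may oxidise the electron-rich free phenol of ring A, which has a methoxy group para to it. The open β-ketoaldehyde may also enolise before ring closure, with loss of C3 configuration or dehydration towards a chromone. The fallback sets out from 19 and reverses the order of unmasking, so that the oxidant never meets a free phenol. Ozonolysis of the vinyl group (O3, CH2Cl2, −78 °C, indicator dye, then PPh3) should give (2R)-3-{4,6-bis(benzyloxy)-2-[(tert-butyldimethylsilyl)oxy]-5-methoxy-3-methylphenyl}-2-[(S)-[4-(benzyloxy)phenyl](hydroxy)methyl]-3-oxopropanal F3. F3 is carried on cold and without purification, since it is itself a β-ketoaldehyde that can enolise at C3. Buffered desilylation (Bu4NF, AcOH, THF, 0 °C) frees O1, which closes the hemiacetal at once and returns to the route at 23.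

3. Step 14. The benzylic C–OH bond, activated by the para-oxygenated ring B, may be hydrogenolysed along with the benzyl ethers, or the hemiacetal may dehydrate to a chromone on the catalyst. The fallback sets out from 23 and masks both hydroxyl groups before the hydrogenolysis. Silylation (Et3SiCl, imidazole, DMF, 0 °C) should give the bis(triethylsilyl) ether of 23 at the C2 and carbinol oxygens F4. Hydrogenolysis (H2, 10% Pd/C, EtOAc) should then give the corresponding tri-phenol bis(triethylsilyl) ether F5, in which the bulky silyl ether slows benzylic C–O cleavage and the silyl acetal locks ring C. Buffered fluoride (HF·pyridine, pyridine, THF, 0 °C) removes both silyl groups and returns to the route at 24.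

Further compounds
F1 | step 11 | 1-{4,6-bis(benzyloxy)-2-[(tert-butyldimethylsilyl)oxy]-5-methoxy-3-methylphenyl}but-3-en-1-ol (racemic) | COc1c(OCc2ccccc2)c(C)c(O[Si](C)(C)C(C)(C)C)c(C(O)CC=C)c1OCc1ccccc1
F2 | step 11 | 1-{4,6-bis(benzyloxy)-2-[(tert-butyldimethylsilyl)oxy]-5-methoxy-3-methylphenyl}but-3-en-1-one | COc1c(OCc2ccccc2)c(C)c(O[Si](C)(C)C(C)(C)C)c(C(=O)CC=C)c1OCc1ccccc1
F3 | step 13 | (2R)-3-{4,6-bis(benzyloxy)-2-[(tert-butyldimethylsilyl)oxy]-5-methoxy-3-methylphenyl}-2-[(S)-[4-(benzyloxy)phenyl](hydroxy)methyl]-3-oxopropanal | COc1c(OCc2ccccc2)c(C)c(O[Si](C)(C)C(C)(C)C)c(c1OCc1ccccc1)C(=O)[C@H]([C@H](O)c1ccc(OCc2ccccc2)cc1)C=O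
F4 | step 14 | bis(triethylsilyl) ether of 23 (C2 oxygen and carbinol oxygen silylated, ring configuration as in 23) | COc1c(OCc2ccccc2)c(C)c2c(c1OCc1ccccc1)C(=O)[C@H]([C@H](O[Si](CC)(CC)CC)c1ccc(OCc3ccccc3)cc1)[C@@H](O[Si](CC)(CC)CC)O2
F5 | step 14 | bis(triethylsilyl) ether of 24 (C2 oxygen and carbinol oxygen silylated, three phenols free) | COc1c(O)c(C)c2c(c1O)C(=O)[C@H]([C@H](O[Si](CC)(CC)CC)c1ccc(O)cc1)[C@@H](O[Si](CC)(CC)CC)O2
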